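**Retrosynthetic overview**
1. The ketone–aryl bond is cut. The acyl half is the N-methoxy-N-methylamide 6 of 4-silyloxy-3,5-diprenylcinnamic acid; the other half is 2-methyl-4H-pyran-4-one 10, whose methyl carbon becomes C1' of ring A.
2. Enabling feature: in ring A the ketone carbon sits on C1', oxygen on C2' and C4', hydrogen on C3', C5' and C6'. The array O=C–C1'–C2'(O)–C3'–C4'(O)–C5'–C6' is a folded 1,3,5,7-polycarbonyl chain, i.e. the ring-opened form of a 2-(acylmethyl)-4-pyranone (O1 → O on C2', C4=O → O on C4', C6 → C6').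
3. Key step: lithiated 10 is C-acylated by 6 (ketone–C1' bond). Methoxide then opens the pyranone, the chain recloses C1'–C6' to benzene ring A, and the silyl ether falls off, so all three phenols appear in the same flask.
4. Ring order: ring B is bought as 4-iodophenol and dressed by double ortho-prenylation, Heck reaction and silylation; ring A is formed last, in the key step. Pyranone 10 comes from 4-methoxybut-3-en-2-one and acetyl chloride.

Key step: step 5

Remark: ring A carbons are called C1' to C6' (C1' bears the ketone) and pyranone atoms O1, C2 to C6; polycarbonyl intermediates are drawn as keto tautomers although they react as enolates.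

**Step 1**
Reactants: 1 4-iodophenol; 2 1-bromo-3-methylbut-2-ene (prenyl bromide)
Product: 3 4-iodo-2,6-bis(3-methylbut-2-en-1-yl)phenol
Conditions: NaH (2.2 equiv), toluene, 0 °C to rt; 2 (2.2 equiv), rt
Reagents that add atoms: none
Why: Ortho-selective C-allylation of a phenoxide (the tight sodium phenoxide ion pair in a non-polar solvent attacks the primary carbon of prenyl bromide through its ortho carbon, then re-aromatises), run twice in one pot: iodine blocks the para position, toluene disfavours O-alkylation, and attack at the CH2 terminus should deliver the linear 3-methylbut-2-enyl groups.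

**Step 2**
Reactants: 3 4-iodo-2,6-bis(3-methylbut-2-en-1-yl)phenol; 4 N-methoxy-N-methylprop-2-enamide
Product: 5 (2E)-3-[4-hydroxy-3,5-bis(3-methylbut-2-en-1-yl)phenyl]-N-methoxy-N-methylprop-2-enamide
Conditions: Pd(OAc)2 (5 mol %), P(o-tol)3 (10 mol %), Et3N, DMF, 80 °C
Reagents that add atoms: none
Why: Mizoroki–Heck reaction: zerovalent palladium inserts into the unhindered C–I bond, the electron-poor acrylamide inserts, and syn β-hydride elimination should give the E enamide, while the trisubstituted prenyl alkenes do not insert and the free phenol is tolerated.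

**Step 3**
Reactants: 5 (2E)-3-[4-hydroxy-3,5-bis(3-methylbut-2-en-1-yl)phenyl]-N-methoxy-N-methylprop-2-enamide
Product: 6 (2E)-3-{4-[(tert-butyldimethylsilyl)oxy]-3,5-bis(3-methylbut-2-en-1-yl)phenyl}-N-methoxy-N-methylprop-2-enamide
Conditions: TBSCl, imidazole, DMF, 40 °C
Reagents that add atoms: tert-butyldimethylsilyl chloride, CC(C)(C)[Si](C)(C)Cl
Why: Imidazole-mediated silyl ether formation masks the phenol, which would otherwise quench the dienolate of step 5 and deactivate the amide as its phenoxide; a silyl ether is chosen because methoxide removes it again in the key step.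

**Step 4**
Reactants: 7 (3E)-4-methoxybut-3-en-2-one (2 equiv); 8 acetyl chloride
Product: 10 2-methyl-4H-pyran-4-one, via methoxyvinyl diketone 9 (not isolated)
Conditions: LiN(SiMe3)2 (2 equiv), THF, −78 °C; AcCl, −78 °C; then TFA, CH2Cl2, rt
Reagents that add atoms: none
Why: Claisen-type C-acylation of the kinetic lithium enolate of 7 by acetyl chloride (the second equivalent of enolate takes up the acidic diketone proton) gives diketone 9, whose enol oxygen closes onto the methoxyvinyl carbon under acid by 6-endo-trig oxa-Michael addition and loss of methanol, a standard 4-pyranone synthesis.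

**Step 5**
Reactants: 10 2-methyl-4H-pyran-4-one; 6 (2E)-3-{4-[(tert-butyldimethylsilyl)oxy]-3,5-bis(3-methylbut-2-en-1-yl)phenyl}-N-methoxy-N-methylprop-2-enamide
Product: 16 (2E)-1-(2,4-dihydroxyphenyl)-3-[4-hydroxy-3,5-bis(3-methylbut-2-en-1-yl)phenyl]prop-2-en-1-one, via lithium dienolate 11 (not isolated), via tetrahedral adduct 12 (not isolated), via acylmethylpyranone 13 (not isolated), via methoxyvinyl triketone 14 (not isolated), via silylated chalcone 15 (not isolated)
Conditions: 10 (1.5 equiv), LiN(SiMe3)2 (1.5 equiv), THF, −78 °C; 6, −78 to 0 °C; then NaOMe (5 equiv), MeOH, 60 °C; cold 1 M HCl work-up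
Reagents that add atoms: none
Why: LiN(SiMe3)2 removes the most acidic C–H of 10 (the C2 methyl group, a vinylogous α-position) to give dienolate 11, whose exocyclic carbon attacks the amide carbonyl of 6 to give the N,O-chelated adduct 12, and methanol collapses this to ketone 13, so the bond between the ketone carbon and the future C1' is made by a Weinreb ketone synthesis with a pyranone dienolate (Claisen-type acylation). Methoxide then adds to the unsubstituted C6 of the pyranone, the O1–C6 bond opens to the acyclic methoxyvinyl triketone 14, its doubly activated methylene (C1') attacks the methoxyvinyl carbon (C6') with loss of methoxide, enolization gives the 2,4-dihydroxyphenyl ketone 15, and methoxide finally methanolyses the aryl silyl ether to 16. The closest known reaction type for this second half is the base-induced ring opening and aldol-type reclosure of 2-(2-oxoalkyl)-4-pyranones to acylresorcinols used in biomimetic polyketide synthesis. Ring A is closed by a 6-endo-trig (enolendo) conjugate addition–elimination that forms C1'–C6', and aromatization makes this closure irreversible. No stereocentre is formed, and the E alkene from step 2 should be conserved because methoxide addition to the enone is reversible and returns the more stable E isomer. The selectivities needed are 1,2- over 1,4-attack on the cinnamoyl unit (secured by the chelating amide and the donor-substituted ring B), methoxide attack at C6 instead of C2 (C6 is unsubstituted, C2 carries the enolized side chain), and chalcone-type instead of stilbene-type folding (in 14 the C5' carbon is vinylic and cannot act as a nucleophile, which is why methoxide and not hydroxide is used, while the competing Michael and oxygen closures are reversible).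

**Compound list**
1 | 4-iodophenol | Oc1ccc(I)cc1 | starting material
2 | 1-bromo-3-methylbut-2-ene (prenyl bromide) | CC(C)=CCBr | starting material
3 | 4-iodo-2,6-bis(3-methylbut-2-en-1-yl)phenol | CC(C)=CCc1cc(I)cc(CC=C(C)C)c1O | intermediate
4 | N-methoxy-N-methylprop-2-enamide | C=CC(=O)N(C)OC | starting material
5 | (2E)-3-[4-hydroxy-3,5-bis(3-methylbut-2-en-1-yl)phenyl]-N-methoxy-N-methylprop-2-enamide | CC(C)=CCc1cc(/C=C/C(=O)N(C)OC)cc(CC=C(C)C)c1O | intermediate
6 | (2E)-3-{4-[(tert-butyldimethylsilyl)oxy]-3,5-bis(3-methylbut-2-en-1-yl)phenyl}-N-methoxy-N-methylprop-2-enamide | CC(C)=CCc1cc(/C=C/C(=O)N(C)OC)cc(CC=C(C)C)c1O[Si](C)(C)C(C)(C)C | intermediate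
7 | (3E)-4-methoxybut-3-en-2-one | CO/C=C/C(C)=O | starting material
8 | acetyl chloride | CC(=O)Cl | starting material
9 | (1E)-1-methoxyhex-1-ene-3,5-dione | CO/C=C/C(=O)CC(C)=O | intermediate
10 | 2-methyl-4H-pyran-4-one | CC1=CC(=O)C=CO1 | intermediate
11 | lithium 2-methylidene-2H-pyran-4-olate (lithium dienolate of 10) | [Li]OC1=CC(=C)OC=C1 | intermediate
12 | lithium (3E)-4-{4-[(tert-butyldimethylsilyl)oxy]-3,5-bis(3-methylbut-2-en-1-yl)phenyl}-2-[methoxy(methyl)amino]-1-(4-oxo-4H-pyran-2-yl)but-3-en-2-olate (racemic, transient) | CC(C)=CCc1cc(/C=C/C(O[Li])(CC2=CC(=O)C=CO2)N(C)OC)cc(CC=C(C)C)c1O[Si](C)(C)C(C)(C)C | intermediate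
13 | 2-[(3E)-4-{4-[(tert-butyldimethylsilyl)oxy]-3,5-bis(3-methylbut-2-en-1-yl)phenyl}-2-oxobut-3-en-1-yl]-4H-pyran-4-one | CC(C)=CCc1cc(/C=C/C(=O)CC2=CC(=O)C=CO2)cc(CC=C(C)C)c1O[Si](C)(C)C(C)(C)C | intermediate
14 | (8E)-9-{4-[(tert-butyldimethylsilyl)oxy]-3,5-bis(3-methylbut-2-en-1-yl)phenyl}-1-methoxynona-1,8-diene-3,5,7-trione (enol ether geometry not defined) | COC=CC(=O)CC(=O)CC(=O)/C=C/c1cc(CC=C(C)C)c(O[Si](C)(C)C(C)(C)C)c(CC=C(C)C)c1 | intermediate
15 | (2E)-3-{4-[(tert-butyldimethylsilyl)oxy]-3,5-bis(3-methylbut-2-en-1-yl)phenyl}-1-(2,4-dihydroxyphenyl)prop-2-en-1-one | CC(C)=CCc1cc(/C=C/C(=O)c2ccc(O)cc2O)cc(CC=C(C)C)c1O[Si](C)(C)C(C)(C)C | intermediate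
16 | (2E)-1-(2,4-dihydroxyphenyl)-3-[4-hydroxy-3,5-bis(3-methylbut-2-en-1-yl)phenyl]prop-2-en-1-one | CC(C)=CCc1cc(/C=C/C(=O)c2ccc(O)cc2O)cc(CC=C(C)C)c1O | target

**Step count and risks**
Total steps: 5. Longest linear sequence: 4 steps (steps 1, 2, 3, 5); step 4 is a one-step side branch.

Most likely to fail:

Step 5. The stabilized dienolate may transfer to the electron-rich amide too slowly, or the opened polycarbonyl chain may be drained by retro-Claisen cleavage or by the reversible Michael and oxygen closures before it aromatizes. Fallback, from 6 back to 16, with ring A brought in preformed: commercial 4-bromoresorcinol is protected (MOMCl, i-Pr2NEt, CH2Cl2) to 1-bromo-2,4-bis(methoxymethoxy)benzene F1. Bromine–lithium exchange (n-BuLi, THF, −78 °C) gives [2,4-bis(methoxymethoxy)phenyl]lithium F2, which adds to amide 6 and should give, after work-up, the protected chalcone (2E)-1-[2,4-bis(methoxymethoxy)phenyl]-3-{4-[(tert-butyldimethylsilyl)oxy]-3,5-bis(3-methylbut-2-en-1-yl)phenyl}prop-2-en-1-one F3. Bu4NF (THF, 0 °C) frees the ring B phenol to give (2E)-1-[2,4-bis(methoxymethoxy)phenyl]-3-[4-hydroxy-3,5-bis(3-methylbut-2-en-1-yl)phenyl]prop-2-en-1-one F4, and HCl in MeOH at rt removes both acetals to reach 16.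

Step 1. The phenoxide may alkylate on oxygen, stop after one prenylation, or alkylate twice at the same ortho carbon. Fallback, from 1 back to 5, with the prenyl groups introduced by cross-coupling: 1 is brominated at both ortho positions (Br2, AcOH, rt) to 2,6-dibromo-4-iodophenol F5. An iodide-selective Heck reaction with 4 (Pd(OAc)2, P(o-tol)3, Et3N, DMF, 60 °C) should give (2E)-3-(3,5-dibromo-4-hydroxyphenyl)-N-methoxy-N-methylprop-2-enamide F6. A twofold Stille coupling with tributyl(3-methylbut-2-en-1-yl)stannane (Pd(PPh3)4, CsF, DMF, 90 °C) then leads to 5.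

Step 2. Palladium hydride formed in the Heck cycle may move the prenyl double bonds into conjugation with ring B, divalent palladium may trigger oxidative cyclization of the ortho-prenylphenol, or the electron-rich phenoxide may stall oxidative addition. Fallback, from 3 back to 6, with the alkene made by olefination: 3 is silylated (TBSCl, imidazole, DMF) to tert-butyl[4-iodo-2,6-bis(3-methylbut-2-en-1-yl)phenoxy]dimethylsilane F7. Iodine–lithium exchange (n-BuLi, THF, −78 °C) gives {4-[(tert-butyldimethylsilyl)oxy]-3,5-bis(3-methylbut-2-en-1-yl)phenyl}lithium F8, which is formylated with DMF to 4-[(tert-butyldimethylsilyl)oxy]-3,5-bis(3-methylbut-2-en-1-yl)benzaldehyde F9. A Horner–Wadsworth–Emmons reaction with diethyl {2-[methoxy(methyl)amino]-2-oxoethyl}phosphonate (NaH, THF, 0 °C to rt) should give the E amide 6 directly.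

**Further compounds**
F1 | step 5 | 1-bromo-2,4-bis(methoxymethoxy)benzene | COCOc1ccc(Br)c(OCOC)c1
F2 | step 5 | [2,4-bis(methoxymethoxy)phenyl]lithium | [Li]c1ccc(OCOC)cc1OCOC
F3 | step 5 | (2E)-1-[2,4-bis(methoxymethoxy)phenyl]-3-{4-[(tert-butyldimethylsilyl)oxy]-3,5-bis(3-methylbut-2-en-1-yl)phenyl}prop-2-en-1-one | CC(C)=CCc1cc(/C=C/C(=O)c2ccc(OCOC)cc2OCOC)cc(CC=C(C)C)c1O[Si](C)(C)C(C)(C)C
F4 | step 5 | (2E)-1-[2,4-bis(methoxymethoxy)phenyl]-3-[4-hydroxy-3,5-bis(3-methylbut-2-en-1-yl)phenyl]prop-2-en-1-one | CC(C)=CCc1cc(/C=C/C(=O)c2ccc(OCOC)cc2OCOC)cc(CC=C(C)C)c1O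
F5 | step 1 | 2,6-dibromo-4-iodophenol | Oc1c(Br)cc(I)cc1Br
F6 | step 1 | (2E)-3-(3,5-dibromo-4-hydroxyphenyl)-N-methoxy-N-methylprop-2-enamide | CON(C)C(=O)/C=C/c1cc(Br)c(O)c(Br)c1
F7 | step 2 | tert-butyl[4-iodo-2,6-bis(3-methylbut-2-en-1-yl)phenoxy]dimethylsilane | CC(C)=CCc1cc(I)cc(CC=C(C)C)c1O[Si](C)(C)C(C)(C)C
F8 | step 2 | {4-[(tert-butyldimethylsilyl)oxy]-3,5-bis(3-methylbut-2-en-1-yl)phenyl}lithium | [Li]c1cc(CC=C(C)C)c(O[Si](C)(C)C(C)(C)C)c(CC=C(C)C)c1
F9 | step 2 | 4-[(tert-butyldimethylsilyl)oxy]-3,5-bis(3-methylbut-2-en-1-yl)benzaldehyde | CC(C)=CCc1cc(C=O)cc(CC=C(C)C)c1O[Si](C)(C)C(C)(C)C
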